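**Retrosynthetic overview**

1. Last ring (cyclopentane): C9–C8 bond, by intramolecular alkylation of the cage 1,3-diketone carbanion with a pendant CH2CH2Cl.
2. Key bond (closes the seven-membered rings of the homoadamantane): C4–C5. The bridge aldehyde carbon, as its N–H hydrazone, acts as an alkyl carbanion equivalent (N2 is lost) and adds to the β-carbon of an alkylidene-1,3-dione; both carbons are electrophilic in their native form.
3. The alkylidene-1,3-dione comes from a C-alkyl enolate by oxidation, after retro-aldol opening of an adamantanol.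
4. First two rings (bicyclo[3.3.1]nonane trione; C1–C2 and C12–C14 bonds; sets C1, C12, C3): enantioselective alkylative dearomatization–annulation of a 3,5-dialkyl-2,4,6-trihydroxybenzophenone with 2-formyl-3-methylbut-2-enyl acetate.
5. The arene comes from 2,4,6-trihydroxybenzophenone by C-geranylation and reductive C-alkylation with 4-chloro-2,2-dimethylbutanal.

Labels and assumption: C1 = geranyl-bearing bridgehead, C2 = ring CH2, C3 = ring CH, C4 = bridge CH2, C5 = cyclopentane CH, C6 = cyclopentane CMe2, C7/C8 = cyclopentane CH2, C9 = quaternary carbon between the C10 and C11 ketones, C10 = ketone next to C1, C11 = ketone next to C12, C12 = benzoyl-bearing bridgehead, C13 = bridging ketone, C14 = ring CMe2; the hand of the phase-transfer catalyst in step 8 is assumed to be chosen so that C1 forms as drawn.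

**Route**

Step 1
Reactants: 1 2,4,6-trihydroxybenzophenone; 2 geranyl bromide
Product: 3 3-geranyl-2,4,6-trihydroxybenzophenone
Conditions: 2 (1.0 equiv), KOH (aq., 3 M), 0 → 23 °C
Reagents that add atoms: geranyl bromide (2), CC(C)=CCC/C(C)=C/CBr
Why: C-allylation of the ambident phloroglucinolate (Friedel–Crafts-type C-alkylation) at one of the two equivalent free ring carbons, with the E-alkene untouched and no stereocenter formed.

Step 2
Reactants: 4 isobutyronitrile; 5 1-bromo-2-chloroethane
Product: 7 4-chloro-2,2-dimethylbutanenitrile, via lithiated isobutyronitrile 6 (not isolated)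
Conditions: LiN(i-Pr)2, THF, −78 °C; then 5, −78 → 23 °C
Reagents that add atoms: 1-bromo-2-chloroethane (5), ClCCBr
Why: α-alkylation of a nitrile anion (SN2), selective for the C–Br end because bromide is the better leaving group.

Step 3
Reactants: 7 4-chloro-2,2-dimethylbutanenitrile
Product: 9 4-chloro-2,2-dimethylbutanal, via N-diisobutylaluminium aldimine 8 (not isolated)
Conditions: i-Bu2AlH (1.1 equiv), CH2Cl2, −78 °C; then HCl (aq., 1 M), 0 °C
Reagents that add atoms: water, O
Why: partial hydride reduction of the hindered nitrile stops at the aluminium aldimine, which is hydrolysed to the aldehyde (nitrile-to-aldehyde reduction), the primary chloride being inert.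

Step 4
Reactants: 3 3-geranyl-2,4,6-trihydroxybenzophenone; 9 4-chloro-2,2-dimethylbutanal
Product: 11 3-(4-chloro-2,2-dimethylbutyl)-5-geranyl-2,4,6-trihydroxybenzophenone, via ortho-quinone methide 10 (not isolated)
Conditions: L-proline (20 mol%), diethyl 2,6-dimethyl-1,4-dihydropyridine-3,5-dicarboxylate (1.2 equiv), CH2Cl2, 40 °C
Reagents that add atoms: 4-chloro-2,2-dimethylbutanal (9), CC(C)(CCCl)C=O
Why: three-component reductive alkylation (Knoevenagel condensation at the only free ring carbon, then conjugate hydride transfer from the dihydropyridine to the ortho-quinone methide), which leaves the diaryl ketone, the alkenes and the alkyl chloride alone and creates no stereocenter.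

Step 5
Reactants: 12 diethyl isopropylidenemalonate
Product: 13 2-(propan-2-ylidene)propane-1,3-diol
Conditions: i-Bu2AlH (4.4 equiv), toluene, −78 → 0 °C; aqueous potassium sodium tartrate work-up
Reagents that add atoms: none
Why: 1,2-reduction of both conjugated esters by the electrophilic aluminium hydride gives the allylic diol (ester reduction).

Step 6
Reactants: 13 2-(propan-2-ylidene)propane-1,3-diol
Product: 14 2-(hydroxymethyl)-3-methylbut-2-enal
Conditions: MnO2 (10 equiv), CH2Cl2, 23 °C
Reagents that add atoms: none
Why: allylic alcohol oxidation stops after one hydroxyl because the enal formed deactivates the remaining allylic alcohol.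

Step 7
Reactants: 14 2-(hydroxymethyl)-3-methylbut-2-enal
Product: 15 2-formyl-3-methylbut-2-en-1-yl acetate
Conditions: Ac2O, pyridine, 4-(dimethylamino)pyridine (5 mol%), CH2Cl2, 0 °C
Reagents that add atoms: acetic anhydride, CC(=O)OC(C)=O
Why: nucleophile-catalysed O-acetylation of the primary allylic alcohol.

Step 8
Reactants: 11 3-(4-chloro-2,2-dimethylbutyl)-5-geranyl-2,4,6-trihydroxybenzophenone; 15 2-formyl-3-methylbut-2-en-1-yl acetate
Product: 18 adamantanol aldol adduct, via C-alkylated dienone 16 (not isolated), via bicyclic enol aldehyde 17 (not isolated)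
Conditions: 2,7-bis[(O(9)-allylhydrocinchoninium-1-yl)methyl]naphthalene dibromide or its hydrocinchonidinium pseudoenantiomer (25 mol%, whichever delivers the R dienone 16), CsOH·H2O (5 equiv), 4 Å molecular sieves, CH2Cl2, −50 °C
Reagents that add atoms: 2-formyl-3-methylbut-2-en-1-yl acetate (15), CC(C)=C(COC(C)=O)C=O
Why: alkylative dearomatization–annulation as established for 3,5-dialkyl-2,4,6-trihydroxybenzophenones (SN2 C-alkylation at the less hindered geranyl-bearing carbon inside the chiral ammonium phenoxide ion pair sets C1, intramolecular Michael addition of the benzoyl-bearing carbon to the CMe2 terminus sets C12 and C3 with the formyl group endo, and aldol closure of C9 onto that aldehyde traps the product), the C4 carbinol and C9 centers being erased in step 9.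

Step 9
Reactants: 18 adamantanol aldol adduct
Product: 20 alkylidene-dione aldehyde, via ring-opened silver enolate 19 (not isolated)
Conditions: 2,2,6,6-tetramethylpiperidin-1-oxyl (2.2 equiv), Ag2O (1.2 equiv), THF, 0 → 23 °C
Reagents that add atoms: none
Why: the basic oxide deprotonates the strained β-hydroxy diketone and retro-aldol opening gives the ring-opened silver enolate, which passes one electron to monovalent silver and then loses a C5 hydrogen atom to the nitroxyl (ortho-quinone-methide-type oxidation of alkylated acylphloroglucinols) to give the alkylidene-1,3-dione, which cannot tautomerise because C6 is quaternary; C1, C12 and C3 are untouched and the two alkene isomers interconvert.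

Step 10
Reactants: 20 alkylidene-dione aldehyde
Product: 23 chloro diketone, via hydrazone 21 (not isolated), via diazene adduct 22 (not isolated)
Conditions: N2H4·H2O (1.1 equiv), 3 Å molecular sieves, THF, 0 °C; then [Ru(p-cymene)Cl2]2 (2.5 mol%), Ph2P(CH2)3PPh2 (5 mol%), K3PO4 (25 mol%), CsF, THF, 50 °C
Reagents that add atoms: none
Why: Proposed new method: the aldehyde carbon C4, as its N–H hydrazone (the three ring ketones and the benzoyl ketone are flanked by quaternary carbons and do not condense), reacts through carbon as an alkyl carbanion equivalent, the closest known reaction type being the ruthenium-catalysed 1,4-addition of aldehyde hydrazones to electron-poor alkenes, and adds to the β-carbon C5 of the alkylidene-1,3-dione, which the endo formyl group holds on the axis of its π-lobe, after which base-induced loss of N2 from the diazene (Wolff–Kishner-type) leaves C4H2 and C9–H; C5 is set here because the diazenyl nitrogen on C4 turns to the C2H2 side away from the C14 methyls, so the alkylidene isomer that reacts keeps its CMe2 group on the other side, cis to the C11 carbonyl, and the equilibrating isomers funnel through that transition state.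

Step 11
Reactants: 23 chloro diketone
Product: 25 CNP0168637.1 (target), via potassium carbanion 24 (not isolated)
Conditions: KN(SiMe3)2 (1.2 equiv), THF, −78 → 23 °C
Reagents that add atoms: none
Why: intramolecular 5-exo-tet alkylation of the cage 1,3-diketone carbanion (as in bridgehead metalation–alkylation of bicyclo[3.3.1]nonane triones), where C9–H is the only acidic hydrogen and the chloroethyl arm can reach only the exo lobe of C9, so C9 forms with retention and the cyclopentane closes cis on the C9–C5 bond.

**Compound list**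

1 | 2,4,6-trihydroxybenzophenone | O=C(c1ccccc1)c1c(O)cc(O)cc1O | starting material
2 | geranyl bromide, (2E)-1-bromo-3,7-dimethylocta-2,6-diene | CC(C)=CCC/C(C)=C/CBr | starting material
3 | 3-geranyl-2,4,6-trihydroxybenzophenone | CC(C)=CCC/C(C)=C/Cc1c(O)cc(O)c(C(=O)c2ccccc2)c1O | intermediate
4 | isobutyronitrile | CC(C)C#N | starting material
5 | 1-bromo-2-chloroethane | ClCCBr | starting material
6 | lithiated isobutyronitrile (lithium keteniminate) | [Li+].CC(C)=C=[N-] | intermediate (not isolated)
7 | 4-chloro-2,2-dimethylbutanenitrile | CC(C)(CCCl)C#N | intermediate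
8 | N-diisobutylaluminium aldimine of 4-chloro-2,2-dimethylbutanal | CC(C)C[Al](CC(C)C)N=CC(C)(C)CCCl | intermediate (not isolated)
9 | 4-chloro-2,2-dimethylbutanal | CC(C)(CCCl)C=O | intermediate
10 | ortho-quinone methide from 3 and 9 (alkylidene on the ring carbon that was free) | CC(C)=CCC/C(C)=C/CC1=C(O)C(C(=O)c2ccccc2)=C(O)C(=CC(C)(C)CCCl)C1=O | intermediate (not isolated)
11 | 3-(4-chloro-2,2-dimethylbutyl)-5-geranyl-2,4,6-trihydroxybenzophenone | CC(C)=CCC/C(C)=C/Cc1c(O)c(CC(C)(C)CCCl)c(O)c(C(=O)c2ccccc2)c1O | intermediate
12 | diethyl isopropylidenemalonate | CCOC(=O)C(=C(C)C)C(=O)OCC | starting material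
13 | 2-(propan-2-ylidene)propane-1,3-diol | CC(C)=C(CO)CO | intermediate
14 | 2-(hydroxymethyl)-3-methylbut-2-enal | CC(C)=C(CO)C=O | intermediate
15 | 2-formyl-3-methylbut-2-en-1-yl acetate | CC(C)=C(COC(C)=O)C=O | intermediate
16 | C-alkylated dienone: dearomatized ring with quaternary C1 carrying geranyl and the 2-formyl-3-methylbut-2-enyl group, C1 configured as in the target | CC(C)=CCC/C(C)=C/C[C@@]1(CC(C=O)=C(C)C)C(O)=C(CC(C)(C)CCCl)C(O)=C(C(=O)c2ccccc2)C1=O | intermediate (not isolated)
17 | bicyclic enol aldehyde: bicyclo[3.3.1]nonane with C1-geranyl, C12-benzoyl, C13 bridging ketone, C14 gem-dimethyl, endo formyl on C3, enolised C10/C11 dione carrying the chlorodimethylbutyl group on C9 | CC(C)=CCC/C(C)=C/C[C@@]12C[C@@H](C=O)C(C)(C)[C@](C(=O)c3ccccc3)(C2=O)C(O)=C(CC(C)(C)CCCl)C1=O | intermediate (not isolated)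
18 | adamantanol aldol adduct: 17 closed by a C9–C4 bond, secondary OH on C4, carbinol configuration not controlled and later erased | CC(C)=CCC/C(C)=C/C[C@@]12C[C@@H]3C(C)(C)[C@](C(=O)c4ccccc4)(C2=O)C(=O)[C@@](CC(C)(C)CCCl)(C3O)C1=O | intermediate
19 | ring-opened silver enolate: bicyclo[3.3.1]nonane with C1-geranyl, C12-benzoyl, C13 bridging ketone, C14 gem-dimethyl, endo formyl on C3, the C10/C11 dione present as its enolate with a monovalent silver counter-ion, chlorodimethylbutyl group on C9 | [Ag+].CC(C)=CCC/C(C)=C/C[C@@]12C[C@@H](C=O)C(C)(C)[C@](C(=O)c3ccccc3)(C2=O)C([O-])=C(CC(C)(C)CCCl)C1=O | intermediate (not isolated)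
20 | alkylidene-dione aldehyde: bicyclo[3.3.1]nonane trione with endo formyl on C3 and a C9=C5 alkylidene, CMe2 group cis to the C11 carbonyl in the reacting isomer shown | CC(C)=CCC/C(C)=C/C[C@@]12C[C@@H](C=O)C(C)(C)[C@](C(=O)c3ccccc3)(C2=O)C(=O)/C(=C\C(C)(C)CCCl)C1=O | intermediate
21 | (E)-N–H hydrazone of 20 at C4 | CC(C)=CCC/C(C)=C/C[C@@]12C[C@@H](/C=N/N)C(C)(C)[C@](C(=O)c3ccccc3)(C2=O)C(=O)/C(=C\C(C)(C)CCCl)C1=O | intermediate (not isolated)
22 | diazene adduct: homoadamantane with C4–C5 bond formed, N=NH on C4 (configuration transient), C9–H exo | CC(C)=CCC/C(C)=C/C[C@@]12C[C@H]3C(N=N)[C@H](C(C)(C)CCCl)[C@@H](C1=O)C(=O)[C@@](C(=O)c1ccccc1)(C2=O)C3(C)C | intermediate (not isolated)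
23 | chloro diketone: homoadamantane trione with C4H2, C5–H on the C10 side, 4-chloro-2-methylbutan-2-yl on C5, C9–H exo | CC(C)=CCC/C(C)=C/C[C@@]12C[C@H]3C[C@H](C(C)(C)CCCl)[C@@H](C1=O)C(=O)[C@@](C(=O)c1ccccc1)(C2=O)C3(C)C | intermediate
24 | potassium carbanion of 23 at C9 (pyramidal, lone pair exo) | [K+].CC(C)=CCC/C(C)=C/C[C@@]12C[C@H]3C[C@H](C(C)(C)CCCl)[C-](C1=O)C(=O)[C@@](C(=O)c1ccccc1)(C2=O)C3(C)C | intermediate (not isolated)
25 | CNP0168637.1 | CC(C)=CCC/C(C)=C/C[C@@]12C[C@H]3C[C@@H]4C(C)(C)CC[C@]4(C1=O)C(=O)[C@@](C(=O)c1ccccc1)(C2=O)C3(C)C | target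

**Step count**

Total steps: 11. Longest linear sequence: 7 steps (4 → 7 → 9 → 11 → 18 → 20 → 23 → 25; the branch from 12 is equally long).

**Three steps most likely to fail**

Step 10 (carbon attack of the hydrazone may lose to N-attack, to enamine-type attack from C3, or give the wrong C5 epimer). The fallback sets out from 20 and comes back at 23. A triazolylidene carbene, made from 2-mesityl-6,7-dihydro-5H-pyrrolo[2,1-c][1,2,4]triazol-2-ium chloride and N,N-diisopropylethylamine in toluene at 60 °C, would turn the aldehyde into its Breslow intermediate. This acyl anion equivalent adds to C5 in an intramolecular Stetter reaction and gives the 4-oxo chloro diketone F1. Its C4 ketone is the only carbonyl not flanked by a quaternary carbon, so 4-methylbenzenesulfonohydrazide in ethanol would give the C4 tosylhydrazone F2. Catecholborane followed by NaOAc·3H2O at 60 °C would then reduce C4 to CH2 and deliver 23.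

Step 8 (regiochemistry of the first alkylation and of the Michael addition, and the level of enantioselectivity, are untested for this substrate). The fallback sets out from 11 and comes back at 18. With LiN(SiMe3)2 in THF, 11 and 15 would give 18 as the racemate, that is together with the enantiomer of 18 F3. Esterification with (S)-2-methoxy-2-phenylacetic acid, N,N'-dicyclohexylcarbodiimide and 4-(dimethylamino)pyridine would give two diastereomers, the (S)-2-methoxy-2-phenylacetate of 18 F4 and the (S)-2-methoxy-2-phenylacetate of the enantiomer F5. After chromatographic separation, K2CO3 in methanol would cleave F4 and return enantiopure 18.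

Step 11 (the C9 carbanion is a cage carbanion with poor overlap to the two carbonyls, so deprotonation may be too slow). The fallback sets out from 20 and comes back at 25. NaI in acetone would give the iodo alkylidene-dione aldehyde F6, and hydrazine would give the iodo hydrazone F7. Under the step 10 conditions in a strictly aprotic medium, the C9 carbanion released by the conjugate addition would be trapped by the iodide before it is protonated (Michael-initiated ring closure). This gives the cyclised diazene F8, which loses N2 to give 25, so no separate deprotonation is needed.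

**Further compounds**

F1 | step 10 | 4-oxo chloro diketone (23 with a ketone at C4) | CC(C)=CCC/C(C)=C/C[C@@]12C[C@H]3C(=O)[C@H](C(C)(C)CCCl)[C@@H](C1=O)C(=O)[C@@](C(=O)c1ccccc1)(C2=O)C3(C)C
F2 | step 10 | C4 tosylhydrazone of F1 | CC(C)=CCC/C(C)=C/C[C@@]12C[C@H]3C(=NNS(=O)(=O)c4ccc(C)cc4)[C@H](C(C)(C)CCCl)[C@@H](C1=O)C(=O)[C@@](C(=O)c1ccccc1)(C2=O)C3(C)C
F3 | step 8 | enantiomer of 18 | CC(C)=CCC/C(C)=C/C[C@]12C[C@H]3C(C)(C)[C@@](C(=O)c4ccccc4)(C2=O)C(=O)[C@](CC(C)(C)CCCl)(C3O)C1=O
F4 | step 8 | (S)-2-methoxy-2-phenylacetate of 18 | CC(C)=CCC/C(C)=C/C[C@@]12C[C@@H]3C(C)(C)[C@](C(=O)c4ccccc4)(C2=O)C(=O)[C@@](CC(C)(C)CCCl)(C3OC(=O)[C@@H](OC)c4ccccc4)C1=O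
F5 | step 8 | (S)-2-methoxy-2-phenylacetate of the enantiomer of 18 | CC(C)=CCC/C(C)=C/C[C@]12C[C@H]3C(C)(C)[C@@](C(=O)c4ccccc4)(C2=O)C(=O)[C@](CC(C)(C)CCCl)(C3OC(=O)[C@@H](OC)c4ccccc4)C1=O
F6 | step 11 | iodo alkylidene-dione aldehyde (20 with I in place of Cl) | CC(C)=CCC/C(C)=C/C[C@@]12C[C@@H](C=O)C(C)(C)[C@](C(=O)c3ccccc3)(C2=O)C(=O)/C(=C\C(C)(C)CCI)C1=O
F7 | step 11 | iodo hydrazone (N–H hydrazone of F6) | CC(C)=CCC/C(C)=C/C[C@@]12C[C@@H](/C=N/N)C(C)(C)[C@](C(=O)c3ccccc3)(C2=O)C(=O)/C(=C\C(C)(C)CCI)C1=O
F8 | step 11 | cyclised diazene (25 with N=NH on C4) | CC(C)=CCC/C(C)=C/C[C@@]12C[C@H]3C(N=N)[C@@H]4C(C)(C)CC[C@]4(C1=O)C(=O)[C@@](C(=O)c1ccccc1)(C2=O)C3(C)C
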